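## Retrosynthetic overview

- (+)-Nortrachelogenin ⇐ its tri-O-acetate by global deacetylation.
- Tri-O-acetate ⇐ one-step radical 1,2-dibenzylation of the captodative enol acetate 3-acetoxyfuran-2(5H)-one with two 4-acetoxy-3-methoxybenzyl radicals. The C4–CH2Ar bond forms by enantioselective radical conjugate addition under a chiral Mg Lewis acid, and the C3–CH2Ar bond by radical–radical coupling anti to it, so both stereocentres are set in this step.
- 3-Acetoxyfuran-2(5H)-one ⇐ α-hydroxy-γ-butyrolactone by oxidation and enol acetylation.
- Benzyl bromide ⇐ p-cresol by ortho-bromination, Cu-catalysed methoxylation, acetylation and benzylic bromination.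
- Ring order: no ring is constructed. The lactone ring comes from α-hydroxy-γ-butyrolactone and both arenes from p-cresol.

The enantiomer of the inda-box/Mg complex is chosen to deliver the benzyl radical to the face of C4 that gives (4R).

## Route

Step 1
Reactants: 1, 4-methylphenol (p-cresol)
Product: 2, 2-bromo-4-methylphenol
Conditions: Br2 (1.0 equiv), CH2Cl2, 0 °C
Reagents that add atoms: bromine, BrBr
Why: Electrophilic aromatic bromination; the para position is blocked, so the phenol directs to its ortho position (no stereocentre).

Step 2
Reactants: 2, 2-bromo-4-methylphenol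
Product: 3, 2-methoxy-4-methylphenol (creosol)
Conditions: NaOMe (4 equiv, 25% in MeOH), CuBr (10 mol%), DMF, 110 °C; then aq. HCl
Reagents that add atoms: sodium methoxide, [Na+].[O-]C
Why: Copper-catalysed Ullmann-type methoxylation of the aryl bromide; the free phenol is tolerated as its phenoxide, as in the standard conversion of o-bromophenols to guaiacols.

Step 3
Reactants: 3, 2-methoxy-4-methylphenol
Product: 4, 2-methoxy-4-methylphenyl acetate
Conditions: Ac2O, pyridine, DMAP (cat.), CH2Cl2, rt
Reagents that add atoms: acetic anhydride, CC(=O)OC(C)=O
Why: Phenol O-acylation; the acetate removes the radical-quenching phenolic O–H and deactivates the ring toward ionic bromination in the next step.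

Step 4
Reactants: 4, 2-methoxy-4-methylphenyl acetate
Product: 5, 4-(bromomethyl)-2-methoxyphenyl acetate
Conditions: NBS (1.05 equiv), AIBN (5 mol%), PhCF3, 85 °C
Reagents that add atoms: N-bromosuccinimide, O=C1CCC(=O)N1Br
Why: Wohl–Ziegler radical-chain benzylic bromination; bromine-atom abstraction is selective for the benzylic C–H over the OCH3 and acetyl C–H bonds.

Step 5
Reactants: 6, 3-hydroxyoxolan-2-one (racemic α-hydroxy-γ-butyrolactone)
Product: 7, 2-oxo-2,5-dihydrofuran-3-yl acetate (3-acetoxyfuran-2(5H)-one)
Conditions: Dess–Martin periodinane (1.2 equiv), CH2Cl2, 0 °C → rt; then Ac2O (2 equiv), Et3N (3 equiv), DMAP (5 mol%), 0 °C, one pot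
Reagents that add atoms: acetic anhydride, CC(=O)OC(C)=O
Why: Alcohol oxidation gives the α-keto lactone, which exists as its enol and is trapped in situ as the enol acetate before it can self-condense; the stereocentre of 6 is destroyed, so racemic material is used.

Step 6 (key step)
Reactants: 7, 2-oxo-2,5-dihydrofuran-3-yl acetate (1 equiv); 5, 4-(bromomethyl)-2-methoxyphenyl acetate (3 equiv, two benzyl units incorporated)
Product: 8, (3R,4R)-3,4-bis[(4-acetoxy-3-methoxyphenyl)methyl]-2-oxooxolan-3-yl acetate (the two benzyl groups trans; OAc cis to the C4 benzyl)
Conditions: Mg(NTf2)2 (1.0 equiv), the appropriate enantiomer of 2,2'-(cyclopropane-1,1-diyl)bis(cis-3a,8a-dihydro-8H-indeno[1,2-d]oxazole) (1.1 equiv, recovered), (Bu3Sn)2 (1.6 equiv), hν (300–350 nm, Pyrex, low intensity), 4 Å MS, CH2Cl2, −20 °C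
Reagents that add atoms: none
Why: Proposed new method: Bu3Sn• from the photolysed distannane abstracts Br from 5 to give the nucleophilic benzyl radical, which adds to C4 of 7 held in a chiral Mg–bis(oxazoline) chelate (lactone C=O and acetate C=O), setting 4R. The resulting tertiary α-acetoxy-α-acyl (captodative) radical has no H-atom donor available and is trapped by a second benzyl radical on the ring face anti to the new C4 benzyl, setting 3R and the trans relationship. Closest known reaction types are bis-addition of two carbon radicals across captodative olefins (addition, then radical–radical cross-coupling), Mg–bis(oxazoline)-mediated enantioselective radical conjugate addition to cyclic α-acyloxy enones, and non-reductive distannane-mediated halide radical additions. Bibenzyl from benzyl-radical dimerisation is the expected by-product, hence the excess of 5 and the low radical flux.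

Step 7
Reactants: 8, the tri-O-acetate
Product: 9, (+)-nortrachelogenin, (3R,4R)-3-hydroxy-3,4-bis[(4-hydroxy-3-methoxyphenyl)methyl]oxolan-2-one
Conditions: LiOH·H2O (8 equiv), degassed THF/MeOH/H2O, 0 °C → rt; then 2 M HCl, rt
Reagents that add atoms: none
Why: Ester saponification removes the two aryl acetates and the tertiary acetate with transient lactone opening, and acidification re-closes the γ-lactone onto the primary alcohol; C3 is quaternary and C4 is not enolisable, so neither stereocentre can epimerise (ee can be upgraded by recrystallisation).

## Compound list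

1 | 4-methylphenol (p-cresol) | Cc1ccc(O)cc1 | starting material
2 | 2-bromo-4-methylphenol | Cc1ccc(O)c(Br)c1 | intermediate
3 | 2-methoxy-4-methylphenol | COc1cc(C)ccc1O | intermediate
4 | 2-methoxy-4-methylphenyl acetate | COc1cc(C)ccc1OC(C)=O | intermediate
5 | 4-(bromomethyl)-2-methoxyphenyl acetate | COc1cc(CBr)ccc1OC(C)=O | intermediate
6 | 3-hydroxyoxolan-2-one (racemic α-hydroxy-γ-butyrolactone) | OC1CCOC1=O | starting material
7 | 2-oxo-2,5-dihydrofuran-3-yl acetate | CC(=O)OC1=CCOC1=O | intermediate
8 | (3R,4R)-3,4-bis[(4-acetoxy-3-methoxyphenyl)methyl]-2-oxooxolan-3-yl acetate | COc1cc(C[C@@H]2COC(=O)[C@@]2(OC(C)=O)Cc2ccc(OC(C)=O)c(OC)c2)ccc1OC(C)=O | intermediate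
9 | (+)-nortrachelogenin, (3R,4R)-3-hydroxy-3,4-bis[(4-hydroxy-3-methoxyphenyl)methyl]oxolan-2-one | COc1cc(C[C@@H]2COC(=O)[C@@]2(O)Cc2ccc(O)c(OC)c2)ccc1O | target

## Totals and risks

Total step count: 7.
Longest linear sequence: 6 (steps 1, 2, 3, 4, 6, 7); step 5 is the convergent branch.

Steps most likely to fail:

1. Step 6 (low ee, slow benzyl-radical addition, bibenzyl formation). Fallback: replace catalyst control with a covalent auxiliary. Make the enol (−)-menthyl carbonate instead of the acetate in step 5, run the dibenzylation without Lewis acid at 25 °C, separate the two trans diastereomers by crystallisation or chromatography, then hydrolyse as in step 7.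
2. Step 5 (the free α-keto lactone self-condenses before acetylation). Fallback: avoid the keto lactone altogether. Displace α-bromo-γ-butyrolactone with KOAc to give 3-acetoxyoxolan-2-one, brominate C3 with NBS/hν, and eliminate HBr with Et3N to give 7.
3. Step 4 (ring bromination or over-bromination of the electron-rich arene). Fallback: go through the quinone methide. Oxidise creosol 3 with DDQ in MeOH to 4-(methoxymethyl)-2-methoxyphenol, then treat with acetyl bromide, which cleaves the benzylic methyl ether to the bromide and acetylates the phenol, giving 5 directly.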